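The synthesis cuts the seven-membered oxepene ring O–C5–C4=C3–C2–C1–C10 of the 11-oxabicyclo[4.4.1]undecene core into a four-atom unit (O, C5, C4, C3) and a three-carbon unit (C10, C1, C2). The three-carbon unit is stored as a 1-methylcyclopropane, whose C10–C2 bond acts as a latent cation at C10 and radical at C2. In one flask, alkoxymercuration by the C5 hydroxyl closes the oxepane (O–C10). The resulting C2 mercurial, on hydride treatment, closes the oxepene by radical vinylation at C3, joining two electrophilic carbons. The precursor is a monocyclic trans-butyrolactone carrying a β-iodo Morita–Baylis–Hillman unit at C6 and a (1-methylcyclopropyl)methyl carbinol chain at C7.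

Key step: step 10

Remark on numbering (germacranolide type): C6 = lactone O–CH, C7 = CH bearing C11, C8 = acyloxy CH, C9 = CH2, C10 = quaternary ether carbon (methyl C14), C1 and C2 = the two ring CH2, C3 = vinylic CH, C4 = ester-bearing alkene carbon (ester C15), C5 = ether CH, C11/C12/C13 = lactone α-carbon, carbonyl and methylene.
Assumption: compounds 1, 3, 6, 9, 13, 18 and 23 are taken as commercial.

Step 1
Reactants: 1 (S)-5-(hydroxymethyl)furan-2(5H)-one
Product: 2 (S)-5-[(benzyloxy)methyl]furan-2(5H)-one
Conditions: BnOC(=NH)CCl3, TfOH (cat.), CH2Cl2/cyclohexane, 0 °C to rt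
Reagents that add atoms: benzyl 2,2,2-trichloroacetimidate, N=C(OCc1ccccc1)C(Cl)(Cl)Cl
Why: Acid-catalysed trichloroacetimidate O-benzylation works without base, so the epimerisable C6 centre of the butenolide stays intact.

Step 2
Reactants: 2 (S)-5-[(benzyloxy)methyl]furan-2(5H)-one; 3 1,3-dioxolane (also solvent)
Product: 4 (4S,5S)-5-[(benzyloxy)methyl]-4-(1,3-dioxolan-2-yl)oxolan-2-one
Conditions: Ph2CO (cat.), hν (medium-pressure mercury lamp, Pyrex), neat 3, rt
Reagents that add atoms: none
Why: Benzophenone-sensitised hydrogen abstraction from 3 gives the nucleophilic 1,3-dioxolan-2-yl radical, whose Giese-type conjugate addition to C7 takes place anti to the C6 side chain, setting the trans C6/C7 relationship and bringing in C8 as a masked aldehyde.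

Step 3
Reactants: 4 (4S,5S)-5-[(benzyloxy)methyl]-4-(1,3-dioxolan-2-yl)oxolan-2-one
Product: 5 (2S,3S)-2-[(benzyloxy)methyl]-5-oxooxolane-3-carbaldehyde
Conditions: TFA/H2O, CH2Cl2, 0 °C to rt
Reagents that add atoms: water, O
Why: Acid hydrolysis of the cyclic acetal frees the C8 aldehyde, and C7, although enolisable, already holds the thermodynamically preferred trans arrangement.

Step 4
Reactants: 5 (2S,3S)-2-[(benzyloxy)methyl]-5-oxooxolane-3-carbaldehyde; 6 tributyl(2-methylprop-2-en-1-yl)stannane
Product: 7 (4R,5S)-5-[(benzyloxy)methyl]-4-[(1R)-1-hydroxy-3-methylbut-3-en-1-yl]oxolan-2-one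
Conditions: (R)-BINOL (cat.), Ti(OiPr)4 (cat.), 4 Å MS, CH2Cl2, −20 °C
Reagents that add atoms: none
Why: Keck asymmetric allylation with the BINOL–titanium Lewis acid directs the methallyl group to the Re face of the aldehyde under catalyst control and sets 8R, and the neutral, cold medium avoids migration of the lactone to the new hydroxyl.

Step 5
Reactants: 7 (4R,5S)-5-[(benzyloxy)methyl]-4-[(1R)-1-hydroxy-3-methylbut-3-en-1-yl]oxolan-2-one
Product: 8 tert-butyldimethylsilyl ether of 7 at O8
Conditions: TBSOTf, 2,6-lutidine, CH2Cl2, −78 °C to 0 °C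
Reagents that add atoms: tert-butyldimethylsilyl trifluoromethanesulfonate, CC(C)(C)[Si](C)(C)OS(=O)(=O)C(F)(F)F
Why: Silyl ether formation with the triflate and a hindered base blocks the C8 hydroxyl at once, which rules out translactonisation and later competition with the C5 hydroxyl.

Step 6
Reactants: 8 tert-butyldimethylsilyl ether of 7; 9 diiodomethane
Product: 10 (4S,5S)-5-[(benzyloxy)methyl]-4-[(1R)-1-(tert-butyldimethylsilyloxy)-2-(1-methylcyclopropyl)ethyl]oxolan-2-one
Conditions: Et2Zn, CH2I2, CH2Cl2, 0 °C to rt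
Reagents that add atoms: none
Why: Simmons–Smith cyclopropanation (Furukawa variant) converts the only alkene, an electron-rich 1,1-disubstituted one, into the 1-methylcyclopropane that stores C10, C1 and C2, and no stereocentre is formed because C10 carries two constitutionally equal ring CH2 groups.

Step 7
Reactants: 10 (4S,5S)-5-[(benzyloxy)methyl]-4-[(1R)-1-(tert-butyldimethylsilyloxy)-2-(1-methylcyclopropyl)ethyl]oxolan-2-one
Product: 11 (4S,5S)-4-[(1R)-1-(tert-butyldimethylsilyloxy)-2-(1-methylcyclopropyl)ethyl]-5-(hydroxymethyl)oxolan-2-one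
Conditions: H2 (1 atm), 10% Pd/C, EtOAc, rt
Reagents that add atoms: none
Why: Catalytic hydrogenolysis cleaves only the benzyl ether, since a 1,1-dialkylcyclopropane, the silyl ether and the lactone are inert to H2 over Pd/C at ambient pressure.

Step 8
Reactants: 11 (4S,5S)-4-[(1R)-1-(tert-butyldimethylsilyloxy)-2-(1-methylcyclopropyl)ethyl]-5-(hydroxymethyl)oxolan-2-one
Product: 12 (2S,3S)-3-[(1R)-1-(tert-butyldimethylsilyloxy)-2-(1-methylcyclopropyl)ethyl]-5-oxooxolane-2-carbaldehyde
Conditions: Dess–Martin periodinane, NaHCO3, CH2Cl2, 0 °C to rt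
Reagents that add atoms: none
Why: Dess–Martin oxidation under buffered, non-basic conditions gives the α-acyloxy aldehyde (C5) without epimerisation at C6.

Step 9
Reactants: 12 (2S,3S)-3-[(1R)-1-(tert-butyldimethylsilyloxy)-2-(1-methylcyclopropyl)ethyl]-5-oxooxolane-2-carbaldehyde; 13 methyl propiolate
Product: 14 methyl (Z)-2-{(R)-hydroxy[(2S,3S)-3-{(1R)-1-(tert-butyldimethylsilyloxy)-2-(1-methylcyclopropyl)ethyl}-5-oxooxolan-2-yl]methyl}-3-iodoacrylate
Conditions: MgI2, CH2Cl2, −20 °C to 0 °C
Reagents that add atoms: magnesium iodide, [Mg+2].[I-].[I-]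
Why: In this β-iodo Morita–Baylis–Hillman (halo-aldol) reaction iodide adds to 13 to give a magnesium 3-iodoallenolate that attacks the aldehyde in the polar Felkin–Anh (Cornforth) arrangement anti to the C6–O bond, which sets 5R (5,6-anti), and the aldehyde is met on the side away from iodine, which gives the Z-iodide.

Step 10
Reactants: 14 methyl (Z)-2-{(R)-hydroxy[(2S,3S)-3-{(1R)-1-(tert-butyldimethylsilyloxy)-2-(1-methylcyclopropyl)ethyl}-5-oxooxolan-2-yl]methyl}-3-iodoacrylate
Product: 17 methyl (5R,6S,7S,8R,10S)-8-(tert-butyldimethylsilyloxy)-5,10-epoxygermacr-3-en-12,6-olid-15-oate, via organomercury triflate 15 (not isolated), via alkylmercury hydride 16 (not isolated)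
Conditions: Hg(OTf)2, 2,6-di-tert-butyl-4-methylpyridine, CH2Cl2 (high dilution), −20 °C to rt; then NaBH(OMe)3, CH2Cl2/MeOH, −40 °C to 0 °C
Reagents that add atoms: none
Why: Electrophilic divalent mercury attacks a CH2 corner of the cyclopropane while the C5 hydroxyl opens the adjoining C10–CH2 bond from the rear at the more substituted carbon (Markovnikov sense), which forms O–C10 and leaves a primary C2–Hg bond in 15; hydride exchange gives 16, whose radical chain decomposition releases the nucleophilic C2 radical, this adds to the electrophilic β-carbon C3 of the iodoacrylate, and the adduct radical at C4 expels iodine to restore C3=C4, iodine carrying the chain by abstracting hydrogen from 16. The closest known reaction types are the intramolecular solvomercuration of cyclopropanes, the reductive mercury method of the Giese reaction and radical vinylation by addition and β-elimination. The oxepane closes by 7-exo-tet attack of oxygen on C10 and the oxepene by 7-endo-trig radical addition to C3, the 6-exo alternative at the fully substituted and polarity-mismatched C4 being disfavoured. C10 is the only new stereocentre: the bulkier CH2CH2Hg arm should take the position cis to the acrylate on C5 (both pseudo-equatorial across the ring oxygen), and only this cis isomer can bridge, so that 5R dictates 10S in every molecule that reaches 17. The step needs chemoselective activation of the cyclopropane and a single radical acceptor: all alkenes present are electron-poor and inert to mercury, the C8 oxygen is silylated, the hindered pyridine removes the acid, and the α-methylene lactone is not yet in place. The Z geometry of 14 is of no consequence because C3–C4 rotates freely in the adduct radical and the ring allows only the cis-in-ring alkene, and the C5–H bond lies on the ring face opposite to the C2 radical, which suppresses 1,5-hydrogen transfer.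

Step 11
Reactants: 17 methyl (5R,6S,7S,8R,10S)-8-(tert-butyldimethylsilyloxy)-5,10-epoxygermacr-3-en-12,6-olid-15-oate; 18 N,N-dimethylmethyleneiminium iodide (Eschenmoser's salt)
Product: 21 methyl (5R,6S,7S,8R,10S)-8-(tert-butyldimethylsilyloxy)-5,10-epoxygermacra-3,11(13)-dien-12,6-olid-15-oate, via Mannich base 19 (not isolated), via methiodide 20 (not isolated)
Conditions: LDA, THF, −78 °C; 18, −78 °C to rt; then MeI, MeOH, rt; then aq. NaHCO3, CH2Cl2, rt
Reagents that add atoms: none
Why: Kinetic deprotonation of the lactone CH2 (the most acidic site), Mannich reaction of the enolate with 18 and Hofmann-type elimination of the quaternised amine give the α-methylene lactone, the transient C11 stereocentre being erased.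

Step 12
Reactants: 21 methyl (5R,6S,7S,8R,10S)-8-(tert-butyldimethylsilyloxy)-5,10-epoxygermacra-3,11(13)-dien-12,6-olid-15-oate
Product: 22 methyl (5R,6S,7R,8R,10S)-8-hydroxy-5,10-epoxygermacra-3,11(13)-dien-12,6-olid-15-oate
Conditions: HF·pyridine, THF/pyridine, 0 °C to rt
Reagents that add atoms: none
Why: Fluoride-mediated desilylation under mildly acidic conditions frees the C8 hydroxyl without conjugate addition to the α-methylene lactone and without lactone migration.

Step 13
Reactants: 23 (E)-2-methylbut-2-en-1-ol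
Product: 24 [(2R,3R)-2,3-dimethyloxiran-2-yl]methanol
Conditions: Ti(OiPr)4, D-(−)-diisopropyl tartrate, t-BuOOH, 4 Å MS, CH2Cl2, −20 °C
Reagents that add atoms: tert-butyl hydroperoxide, CC(C)(C)OO
Why: Sharpless asymmetric epoxidation with the D-(−)-tartrate ligand delivers oxygen to one face of the E-allylic alcohol and sets both epoxide centres (2R,3R), the E geometry fixing their relative configuration.

Step 14
Reactants: 24 [(2R,3R)-2,3-dimethyloxiran-2-yl]methanol
Product: 25 (2S,3R)-2,3-dimethyloxirane-2-carboxylic acid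
Conditions: RuCl3 (cat.), NaIO4, MeCN/EtOAc/H2O, 0 °C to rt
Reagents that add atoms: sodium periodate, [Na+].[O-]I(=O)(=O)=O
Why: Ruthenium tetroxide oxidation (RuCl3/NaIO4) takes the primary alcohol to the acid without touching the epoxide, and the descriptor at C2 changes to S only through the priority rules.

Step 15
Reactants: 22 methyl (5R,6S,7R,8R,10S)-8-hydroxy-5,10-epoxygermacra-3,11(13)-dien-12,6-olid-15-oate; 25 (2S,3R)-2,3-dimethyloxirane-2-carboxylic acid
Product: 27 CNP0240298.1, via mixed anhydride 26 (not isolated)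
Conditions: 25, 2,4,6-trichlorobenzoyl chloride, Et3N, toluene, rt; then 22, DMAP, toluene, rt
Reagents that add atoms: none
Why: Yamaguchi esterification through the mixed anhydride and DMAP acylates the hindered secondary C8 hydroxyl with the α-quaternary acid with retention at C8 and at both epoxide centres.

Compound list
1 | (S)-5-(hydroxymethyl)furan-2(5H)-one | O=C1C=C[C@@H](CO)O1 | starting material
2 | (S)-5-[(benzyloxy)methyl]furan-2(5H)-one | O=C1C=C[C@@H](COCc2ccccc2)O1 | intermediate
3 | 1,3-dioxolane | C1COCO1 | starting material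
4 | (4S,5S)-5-[(benzyloxy)methyl]-4-(1,3-dioxolan-2-yl)oxolan-2-one (substituents trans) | O=C1C[C@H](C2OCCO2)[C@@H](COCc2ccccc2)O1 | intermediate
5 | (2S,3S)-2-[(benzyloxy)methyl]-5-oxooxolane-3-carbaldehyde | O=C1C[C@H](C=O)[C@@H](COCc2ccccc2)O1 | intermediate
6 | tributyl(2-methylprop-2-en-1-yl)stannane | C=C(C)C[Sn](CCCC)(CCCC)CCCC | starting material
7 | (4R,5S)-5-[(benzyloxy)methyl]-4-[(1R)-1-hydroxy-3-methylbut-3-en-1-yl]oxolan-2-one | O=C1C[C@H]([C@H](O)CC(C)=C)[C@@H](COCc2ccccc2)O1 | intermediate
8 | (4S,5S)-5-[(benzyloxy)methyl]-4-[(1R)-1-(tert-butyldimethylsilyloxy)-3-methylbut-3-en-1-yl]oxolan-2-one (spatial arrangement as in 7) | O=C1C[C@H]([C@H](O[Si](C)(C)C(C)(C)C)CC(C)=C)[C@@H](COCc2ccccc2)O1 | intermediate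
9 | diiodomethane | ICI | starting material
10 | (4S,5S)-5-[(benzyloxy)methyl]-4-[(1R)-1-(tert-butyldimethylsilyloxy)-2-(1-methylcyclopropyl)ethyl]oxolan-2-one | O=C1C[C@H]([C@H](O[Si](C)(C)C(C)(C)C)CC2(C)CC2)[C@@H](COCc2ccccc2)O1 | intermediate
11 | (4S,5S)-4-[(1R)-1-(tert-butyldimethylsilyloxy)-2-(1-methylcyclopropyl)ethyl]-5-(hydroxymethyl)oxolan-2-one | O=C1C[C@H]([C@H](O[Si](C)(C)C(C)(C)C)CC2(C)CC2)[C@@H](CO)O1 | intermediate
12 | (2S,3S)-3-[(1R)-1-(tert-butyldimethylsilyloxy)-2-(1-methylcyclopropyl)ethyl]-5-oxooxolane-2-carbaldehyde | O=C1C[C@H]([C@H](O[Si](C)(C)C(C)(C)C)CC2(C)CC2)[C@@H](C=O)O1 | intermediate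
13 | methyl propiolate | C#CC(=O)OC | starting material
14 | methyl (Z)-2-{(R)-hydroxy[(2S,3S)-3-{(1R)-1-(tert-butyldimethylsilyloxy)-2-(1-methylcyclopropyl)ethyl}-5-oxooxolan-2-yl]methyl}-3-iodoacrylate | O=C1C[C@H]([C@H](O[Si](C)(C)C(C)(C)C)CC2(C)CC2)[C@@H]([C@H](O)/C(=C/I)C(=O)OC)O1 | intermediate
15 | oxepane organomercury triflate: O–C10 closed, C10 carries CH3 and, cis to the iodoacrylate on C5, CH2CH2HgOTf; C5 to C8 as in 14 | O=C1O[C@H]2[C@H](C1)[C@H](O[Si](C)(C)C(C)(C)C)C[C@](C)(CC[Hg]OS(=O)(=O)C(F)(F)F)O[C@@H]2/C(=C/I)C(=O)OC | intermediate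
16 | alkylmercury hydride derived from 15 (CH2CH2HgH arm) | O=C1O[C@H]2[C@H](C1)[C@H](O[Si](C)(C)C(C)(C)C)C[C@](C)(CC[HgH])O[C@@H]2/C(=C/I)C(=O)OC | intermediate
17 | methyl (5R,6S,7S,8R,10S)-8-(tert-butyldimethylsilyloxy)-5,10-epoxygermacr-3-en-12,6-olid-15-oate (bridged tricycle, CH2 at C11) | C1C(=O)O[C@H]2[C@H]1[C@H](O[Si](C)(C)C(C)(C)C)C[C@]1(C)CCC=C(C(=O)OC)[C@H]2O1 | intermediate
18 | N,N-dimethylmethyleneiminium iodide (Eschenmoser's salt) | C=[N+](C)C.[I-] | starting material
19 | 13-(dimethylamino) derivative of 17 (C11 configuration not controlled, erased in the same step) | CN(C)CC1C(=O)O[C@H]2[C@H]1[C@H](O[Si](C)(C)C(C)(C)C)C[C@]1(C)CCC=C(C(=O)OC)[C@H]2O1 | intermediate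
20 | methiodide of 19 | C[N+](C)(C)CC1C(=O)O[C@H]2[C@H]1[C@H](O[Si](C)(C)C(C)(C)C)C[C@]1(C)CCC=C(C(=O)OC)[C@H]2O1.[I-] | intermediate
21 | methyl (5R,6S,7S,8R,10S)-8-(tert-butyldimethylsilyloxy)-5,10-epoxygermacra-3,11(13)-dien-12,6-olid-15-oate | C=C1C(=O)O[C@H]2[C@H]1[C@H](O[Si](C)(C)C(C)(C)C)C[C@]1(C)CCC=C(C(=O)OC)[C@H]2O1 | intermediate
22 | methyl (5R,6S,7R,8R,10S)-8-hydroxy-5,10-epoxygermacra-3,11(13)-dien-12,6-olid-15-oate | C=C1C(=O)O[C@H]2[C@H]1[C@H](O)C[C@]1(C)CCC=C(C(=O)OC)[C@H]2O1 | intermediate
23 | (E)-2-methylbut-2-en-1-ol | C/C=C(\C)CO | starting material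
24 | [(2R,3R)-2,3-dimethyloxiran-2-yl]methanol | OC[C@@]1(C)O[C@@H]1C | intermediate
25 | (2S,3R)-2,3-dimethyloxirane-2-carboxylic acid | OC(=O)[C@@]1(C)O[C@@H]1C | intermediate
26 | (2S,3R)-2,3-dimethyloxirane-2-carboxylic 2,4,6-trichlorobenzoic anhydride | O=C(OC(=O)[C@@]1(C)O[C@@H]1C)c1c(Cl)cc(Cl)cc1Cl | intermediate
27 | CNP0240298.1, methyl (5R,6S,7R,8R,10S)-8-[(2S,3R)-2,3-dimethyloxirane-2-carbonyloxy]-5,10-epoxygermacra-3,11(13)-dien-12,6-olid-15-oate | C=C1C(=O)O[C@H]2[C@H]1[C@H](OC(=O)[C@@]1(C)O[C@@H]1C)C[C@]1(C)CCC=C(C(=O)OC)[C@H]2O1 | target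

Total step count: 15. Longest linear sequence: 13 steps (steps 1 to 12, then step 15).

Steps most likely to fail

Step 10. The seven-membered etherification may be too slow, so that the mercurated cation loses a proton. Hydrogen transfer to the C2 radical may also outrun the 7-endo closure. The fallback separates the two bond formations and purifies between them. It sets out from 14. Sodium benzenesulfinate in DMF replaces iodide by addition and elimination to give the vinyl sulfone F1. Hg(O2CCF3)2 in CH2Cl2 followed by aqueous KBr gives the isolable oxepane organomercury bromide F2, from which the cis isomer is separated. Iodine in CH2Cl2 converts F2 into the primary iodide F3. Slow addition of (Me3Si)3SiH and AIBN in refluxing toluene then closes C2–C3 by the classical alkyl iodide to vinyl sulfone radical addition with loss of the sulfonyl radical. The fallback comes back to the route at 17.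

Step 9. Facial selectivity in the addition to the α-acyloxy aldehyde may be poor, since weak chelation by magnesium competes with the Felkin–Anh arrangement. The fallback sets out from 14 as its C5 epimer mixture. Dess–Martin oxidation gives the iodoalkylidene keto ester F4. The centre is then reset under reagent control by Corey–Bakshi–Shibata reduction ((R)-Me-CBS, catecholborane, toluene, −78 °C). Hydride goes to the Si face of the ketone, on the model that the trisubstituted iodoalkenyl group is the larger substituent. The fallback comes back at 14.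

Step 11. γ-Deprotonation of the enoate at C2 may compete, followed by loss of the C5–O bridge, and the amide base may attack the ester. The fallback avoids amide bases and sets out from 17. MeOMgOCO2Me (methyl magnesium carbonate) in DMF at 120 °C carboxylates the lactone α-position to give the α-carboxy lactone F5. Aqueous formaldehyde, Et2NH and NaOAc/AcOH then effect a decarboxylative Mannich methylenation. The fallback comes back at 21.

Further compounds
F1 | step 10 | vinyl sulfone analogue of 14 (PhSO2 in place of I) | O=C1C[C@H]([C@H](O[Si](C)(C)C(C)(C)C)CC2(C)CC2)[C@@H]([C@H](O)/C(=C/S(=O)(=O)c2ccccc2)C(=O)OC)O1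
F2 | step 10 | oxepane organomercury bromide (CH2CH2HgBr arm on C10 cis to the sulfonylacrylate on C5) | O=C1O[C@H]2[C@H](C1)[C@H](O[Si](C)(C)C(C)(C)C)C[C@](C)(CC[Hg]Br)O[C@@H]2/C(=C/S(=O)(=O)c1ccccc1)C(=O)OC
F3 | step 10 | oxepane primary iodide (CH2CH2I arm on C10) | O=C1O[C@H]2[C@H](C1)[C@H](O[Si](C)(C)C(C)(C)C)C[C@](C)(CCI)O[C@@H]2/C(=C/S(=O)(=O)c1ccccc1)C(=O)OC
F4 | step 9 | C5 ketone of 14, methyl (Z)-2-acyl-3-iodoacrylate | O=C1C[C@H]([C@H](O[Si](C)(C)C(C)(C)C)CC2(C)CC2)[C@@H](C(=O)/C(=C/I)C(=O)OC)O1
F5 | step 11 | 11-carboxy derivative of 17 | OC(=O)C1C(=O)O[C@H]2[C@H]1[C@H](O[Si](C)(C)C(C)(C)C)C[C@]1(C)CCC=C(C(=O)OC)[C@H]2O1
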